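**Retrosynthetic overview**
- Endgame: target 25 ⇐ MOM removal ⇐ aryl acetate from the aryl O‑TIPS ether ⇐ angelate ester of the (S)‑allylic alcohol 19.
- Key disconnection: the bond between the carbinol carbon and the aryl‑bearing vinyl carbon. The carbinol carbon is used as a chiral α‑oxy carbanion (lithiated homoprenyl carbamate, (+)‑sparteine), an umpoled carbenoid. It is joined to the 1‑arylvinyl boronic ester 13 by boronate formation, 1,2‑shift and oxidation, which sets (S) directly.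
- 13 ⇐ aryl boronic ester 8 by insertion of a C(=CH2) unit with a lithiated epoxysilane carbenoid.
- 8 ⇐ 3‑methoxy‑2‑methylphenol 1 by two directed ortho‑metalations (first O, then B); TIPS on O‑5 and MOM on O‑2 keep the two phenol oxygens distinct.
- No ring is formed; the benzene ring is bought in 1.

Assumption: 1, 9, 14, 20, (+)‑sparteine and all reagents are purchased (9 is otherwise one step from vinyltrimethylsilane and mCPBA).

**Step 1**
Reactants: 1 3‑methoxy‑2‑methylphenol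
Product: 2 (3‑methoxy‑2‑methylphenoxy)tri(propan‑2‑yl)silane
Conditions: TIPSCl, imidazole, DMF, rt
Reagents that add atoms: chlorotri(propan‑2‑yl)silane, CC(C)[Si](Cl)(C(C)C)C(C)C
Why: Imidazole‑promoted O‑silylation of a phenol; the bulky, non‑coordinating TIPS ether does not direct lithiation, so later metalations are steered by OMe and OMOM only.

**Step 2**
Reactants: 2 (3‑methoxy‑2‑methylphenoxy)tri(propan‑2‑yl)silane
Product: 5 2‑methoxy‑3‑methyl‑4‑(triisopropylsilyloxy)phenol, via aryllithium 3 (not isolated), via dimethyl arylboronate 4 (not isolated)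
Conditions: n‑BuLi, TMEDA, Et2O, 0 °C → rt; B(OMe)3, −78 °C → rt; 30% H2O2, AcOH, 0 °C → rt
Reagents that add atoms: hydrogen peroxide, OO
Why: Directed ortho‑metalation at the only ring C–H next to a coordinating group (OMe), borate trapping and ipso‑hydroxylation of the aryl boronate (Hawthorne‑type oxidation) give the phenol.

**Step 3**
Reactants: 5 2‑methoxy‑3‑methyl‑4‑(triisopropylsilyloxy)phenol
Product: 6 [3‑methoxy‑4‑(methoxymethoxy)‑2‑methylphenoxy]tri(propan‑2‑yl)silane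
Conditions: MOMCl, i‑Pr2NEt, CH2Cl2, 0 °C → rt
Reagents that add atoms: chloromethyl methyl ether, COCCl
Why: O‑alkylation (MOM protection) masks the phenol that is free in the target and installs a strong ortho‑directing group.

**Step 4**
Reactants: 6 [3‑methoxy‑4‑(methoxymethoxy)‑2‑methylphenoxy]tri(propan‑2‑yl)silane
Product: 8 2‑[3‑methoxy‑2‑(methoxymethoxy)‑4‑methyl‑5‑(triisopropylsilyloxy)phenyl]‑4,4,5,5‑tetramethyl‑1,3,2‑dioxaborolane, via aryllithium 7 (not isolated)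
Conditions: n‑BuLi, THF, 0 °C; i‑PrOBpin, −78 °C → rt; H2O
Reagents that add atoms: 2‑isopropoxy‑4,4,5,5‑tetramethyl‑1,3,2‑dioxaborolane, CC(C)OB1OC(C)(C)C(C)(C)O1
Why: OMOM‑directed ortho‑lithiation occurs at the single C–H ortho to OMOM, and the aryllithium is trapped by electrophilic borylation.

**Step 5**
Reactants: 8 aryl pinacol boronate from step 4; 9 trimethyl(oxiran‑2‑yl)silane (racemic)
Product: 13 2‑{1‑[3‑methoxy‑2‑(methoxymethoxy)‑4‑methyl‑5‑(triisopropylsilyloxy)phenyl]ethenyl}‑4,4,5,5‑tetramethyl‑1,3,2‑dioxaborolane, via lithiated epoxysilane 10 (not isolated), via boronate complex 11 (not isolated), via lithium alkoxide 12 (not isolated)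
Conditions: 9, s‑BuLi, TMEDA, Et2O, −110 °C; then 8, −110 °C → rt; H2O
Reagents that add atoms: none
Why: Vinylidene homologation of a boronic ester: the lithiated epoxysilane adds to boron, a 1,2‑aryl shift opens the epoxide, and Peterson‑type loss of Me3SiOLi leaves the 1‑arylvinyl boronate (a reaction reported to work for electron‑rich aryl boronic esters).

**Step 6**
Reactants: 14 4‑methylpent‑3‑en‑1‑ol
Product: 15 4‑methylpent‑3‑en‑1‑yl N,N‑di(propan‑2‑yl)carbamate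
Conditions: i‑Pr2NCOCl, Et3N, CH2Cl2, reflux
Reagents that add atoms: N,N‑diisopropylcarbamoyl chloride, CC(C)N(C(C)C)C(=O)Cl
Why: Carbamoylation of the primary alcohol gives the Hoppe carbamate whose C=O directs and stabilises α‑lithiation.

**Step 7 (key step)**
Reactants: 15 4‑methylpent‑3‑en‑1‑yl N,N‑di(propan‑2‑yl)carbamate; 13 1‑arylvinyl pinacol boronate from step 5
Product: 19 (3S)‑2‑[3‑methoxy‑2‑(methoxymethoxy)‑4‑methyl‑5‑(triisopropylsilyloxy)phenyl]‑6‑methylhepta‑1,5‑dien‑3‑ol, via lithiated carbamate 16 (not isolated), via boronate complex 17 (not isolated), via allylic boronic ester 18 (not isolated)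
Conditions: 15 (1.4 equiv), s‑BuLi, (+)‑sparteine, Et2O, −78 °C, 5 h; 13, −78 °C, 1 h, then 35 °C, 12 h; NaBO3·4H2O, THF/H2O, rt
Reagents that add atoms: sodium perborate tetrahydrate, O.O.O.O.[Na+].[O-]OB=O
Why: Hoppe–Aggarwal lithiation–borylation: s‑BuLi/(+)‑sparteine removes the pro‑R α‑hydrogen to give the configurationally stable (R)‑α‑oxy carbanion (the carbinol carbon with reversed polarity, a chiral carbenoid), which is borylated with retention, undergoes a stereospecific 1,2‑shift of the arylvinyl group with inversion (loss of the carbamate) and is oxidised with retention, so the (S) carbinol centre is fixed by the reagent.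

**Step 8**
Reactants: 19 (S)‑allylic alcohol from step 7; 20 angelic acid, (2Z)‑2‑methylbut‑2‑enoic acid
Product: 22 (3S)‑2‑[3‑methoxy‑2‑(methoxymethoxy)‑4‑methyl‑5‑(triisopropylsilyloxy)phenyl]‑6‑methylhepta‑1,5‑dien‑3‑yl (2Z)‑2‑methylbut‑2‑enoate, via mixed anhydride 21 (not isolated)
Conditions: 20, 2,4,6‑trichlorobenzoyl chloride, Et3N, toluene, rt; then 19, 80 °C (no DMAP)
Reagents that add atoms: none
Why: Yamaguchi‑type mixed‑anhydride esterification run without DMAP (Greene angeloylation) acylates the secondary alcohol without Z→E isomerisation and without touching the C–O stereocentre.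

**Step 9**
Reactants: 22 angelate ester from step 8
Product: 24 (3S)‑2‑[5‑(acetyloxy)‑3‑methoxy‑2‑(methoxymethoxy)‑4‑methylphenyl]‑6‑methylhepta‑1,5‑dien‑3‑yl (2Z)‑2‑methylbut‑2‑enoate, via ammonium phenoxide 23 (not isolated)
Conditions: TBAF (1.1 equiv), THF, 0 °C; then Ac2O, 0 °C → rt
Reagents that add atoms: acetic anhydride, CC(=O)OC(C)=O
Why: Fluoride desilylation of the aryl TIPS ether and acetylation of the resulting phenoxide in the same flask (one‑pot desilylation/O‑acylation) place the acetate on O‑5 only, because O‑2 is still a MOM ether.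

**Step 10**
Reactants: 24 MOM‑protected acetate from step 9
Product: 25 (3S)‑2‑[5‑(acetyloxy)‑2‑hydroxy‑3‑methoxy‑4‑methylphenyl]‑6‑methylhepta‑1,5‑dien‑3‑yl (2Z)‑2‑methylbut‑2‑enoate
Conditions: ZnBr2, n‑PrSH, CH2Cl2, 0 °C → rt, 10 min
Reagents that add atoms: none
Why: Lewis acid/thiol cleavage of the aryl MOM ether (acetal cleavage) is fast and leaves the aryl acetate, the allylic angelate and both alkenes intact.

**Compound list**
1 | 3‑methoxy‑2‑methylphenol | COc1cccc(O)c1C | starting material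
2 | (3‑methoxy‑2‑methylphenoxy)tri(propan‑2‑yl)silane | COc1cccc(O[Si](C(C)C)(C(C)C)C(C)C)c1C | intermediate
3 | [2‑methoxy‑3‑methyl‑4‑(triisopropylsilyloxy)phenyl]lithium | COc1c([Li])ccc(O[Si](C(C)C)(C(C)C)C(C)C)c1C | intermediate (not isolated)
4 | dimethyl [2‑methoxy‑3‑methyl‑4‑(triisopropylsilyloxy)phenyl]boronate | COc1c(B(OC)OC)ccc(O[Si](C(C)C)(C(C)C)C(C)C)c1C | intermediate (not isolated)
5 | 2‑methoxy‑3‑methyl‑4‑(triisopropylsilyloxy)phenol | COc1c(O)ccc(O[Si](C(C)C)(C(C)C)C(C)C)c1C | intermediate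
6 | [3‑methoxy‑4‑(methoxymethoxy)‑2‑methylphenoxy]tri(propan‑2‑yl)silane | COCOc1ccc(O[Si](C(C)C)(C(C)C)C(C)C)c(C)c1OC | intermediate
7 | [3‑methoxy‑2‑(methoxymethoxy)‑4‑methyl‑5‑(triisopropylsilyloxy)phenyl]lithium | COCOc1c([Li])cc(O[Si](C(C)C)(C(C)C)C(C)C)c(C)c1OC | intermediate (not isolated)
8 | 2‑[3‑methoxy‑2‑(methoxymethoxy)‑4‑methyl‑5‑(triisopropylsilyloxy)phenyl]‑4,4,5,5‑tetramethyl‑1,3,2‑dioxaborolane | COCOc1c(B2OC(C)(C)C(C)(C)O2)cc(O[Si](C(C)C)(C(C)C)C(C)C)c(C)c1OC | intermediate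
9 | trimethyl(oxiran‑2‑yl)silane (racemic) | C[Si](C)(C)C1CO1 | starting material
10 | [2‑(trimethylsilyl)oxiran‑2‑yl]lithium | C[Si](C)(C)C1([Li])CO1 | intermediate (not isolated)
11 | lithium boronate complex of 8 with 10 (B bears pinacolate, the aryl group and the silyl epoxide carbon) | [Li+].C[Si](C)(C)C1(CO1)[B-]2(OC(C)(C)C(C)(C)O2)c3cc(O[Si](C(C)C)(C(C)C)C(C)C)c(C)c(OC)c3OCOC | intermediate (not isolated)
12 | lithium 2‑aryl‑2‑(pinacolboryl)‑2‑(trimethylsilyl)ethan‑1‑olate (aryl as in 8) | [Li+].[O-]CC([Si](C)(C)C)(B1OC(C)(C)C(C)(C)O1)c2cc(O[Si](C(C)C)(C(C)C)C(C)C)c(C)c(OC)c2OCOC | intermediate (not isolated)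
13 | 2‑{1‑[3‑methoxy‑2‑(methoxymethoxy)‑4‑methyl‑5‑(triisopropylsilyloxy)phenyl]ethenyl}‑4,4,5,5‑tetramethyl‑1,3,2‑dioxaborolane | C=C(B1OC(C)(C)C(C)(C)O1)c2cc(O[Si](C(C)C)(C(C)C)C(C)C)c(C)c(OC)c2OCOC | intermediate
14 | 4‑methylpent‑3‑en‑1‑ol | CC(C)=CCCO | starting material
15 | 4‑methylpent‑3‑en‑1‑yl N,N‑di(propan‑2‑yl)carbamate | CC(C)=CCCOC(=O)N(C(C)C)C(C)C | intermediate
16 | (1R)‑1‑lithio‑4‑methylpent‑3‑en‑1‑yl N,N‑di(propan‑2‑yl)carbamate, as its (+)‑sparteine complex (drawn without the diamine) | [Li][C@H](CC=C(C)C)OC(=O)N(C(C)C)C(C)C | intermediate (not isolated)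
17 | lithium boronate complex of 13 with 16, (R) at the carbamate‑bearing carbon | [Li+].C=C(c1cc(O[Si](C(C)C)(C(C)C)C(C)C)c(C)c(OC)c1OCOC)[B-]2(OC(C)(C)C(C)(C)O2)[C@H](CC=C(C)C)OC(=O)N(C(C)C)C(C)C | intermediate (not isolated)
18 | 2‑{(3S)‑2‑[3‑methoxy‑2‑(methoxymethoxy)‑4‑methyl‑5‑(triisopropylsilyloxy)phenyl]‑6‑methylhepta‑1,5‑dien‑3‑yl}‑4,4,5,5‑tetramethyl‑1,3,2‑dioxaborolane | C=C(c1cc(O[Si](C(C)C)(C(C)C)C(C)C)c(C)c(OC)c1OCOC)[C@H](CC=C(C)C)B2OC(C)(C)C(C)(C)O2 | intermediate (not isolated)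
19 | (3S)‑2‑[3‑methoxy‑2‑(methoxymethoxy)‑4‑methyl‑5‑(triisopropylsilyloxy)phenyl]‑6‑methylhepta‑1,5‑dien‑3‑ol | C=C(c1cc(O[Si](C(C)C)(C(C)C)C(C)C)c(C)c(OC)c1OCOC)[C@H](CC=C(C)C)O | intermediate
20 | angelic acid, (2Z)‑2‑methylbut‑2‑enoic acid | C/C=C(/C)C(=O)O | starting material
21 | (2Z)‑2‑methylbut‑2‑enoic 2,4,6‑trichlorobenzoic anhydride | C/C=C(/C)C(=O)OC(=O)c1c(Cl)cc(Cl)cc1Cl | intermediate (not isolated)
22 | (3S)‑2‑[3‑methoxy‑2‑(methoxymethoxy)‑4‑methyl‑5‑(triisopropylsilyloxy)phenyl]‑6‑methylhepta‑1,5‑dien‑3‑yl (2Z)‑2‑methylbut‑2‑enoate | C=C(c1cc(O[Si](C(C)C)(C(C)C)C(C)C)c(C)c(OC)c1OCOC)[C@H](CC=C(C)C)OC(=O)/C(C)=C\C | intermediate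
23 | tetrabutylammonium 5‑[(3S)‑3‑{[(2Z)‑2‑methylbut‑2‑enoyl]oxy}‑6‑methylhepta‑1,5‑dien‑2‑yl]‑3‑methoxy‑4‑(methoxymethoxy)‑2‑methylphenolate | CCCC[N+](CCCC)(CCCC)CCCC.C=C(c1cc([O-])c(C)c(OC)c1OCOC)[C@H](CC=C(C)C)OC(=O)/C(C)=C\C | intermediate (not isolated)
24 | (3S)‑2‑[5‑(acetyloxy)‑3‑methoxy‑2‑(methoxymethoxy)‑4‑methylphenyl]‑6‑methylhepta‑1,5‑dien‑3‑yl (2Z)‑2‑methylbut‑2‑enoate | C=C(c1cc(OC(C)=O)c(C)c(OC)c1OCOC)[C@H](CC=C(C)C)OC(=O)/C(C)=C\C | intermediate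
25 | (3S)‑2‑[5‑(acetyloxy)‑2‑hydroxy‑3‑methoxy‑4‑methylphenyl]‑6‑methylhepta‑1,5‑dien‑3‑yl (2Z)‑2‑methylbut‑2‑enoate | C=C(c1cc(OC(C)=O)c(C)c(OC)c1O)[C@H](CC=C(C)C)OC(=O)/C(C)=C\C | target

**Totals**
Total step count: 10. Longest linear sequence: 9 (steps 1–5 and 7–10; step 6 is a one‑step side branch).

**Three steps most likely to fail, with fallbacks**

Risk 1, step 7. The boronic ester 13 is hindered (α‑aryl, ortho‑OMOM), so boronate formation or the 1,2‑shift may be slow, and the allylic boronate 18 could undergo 1,3‑boron shift before oxidation. The fallback keeps the same chiral α‑oxy carbanion but forms the C–C bond by cross‑coupling with retention; it sets out from 13 and 15 and returns at 19. Boronate 13 is converted with NaOH and I2 in THF/H2O at 0 °C into the vinyl iodide [5‑(1‑iodoethenyl)‑3‑methoxy‑4‑(methoxymethoxy)‑2‑methylphenoxy]tri(propan‑2‑yl)silane F3. Carbamate 15 is lithiated as before (s‑BuLi, (+)‑sparteine, Et2O, −78 °C) to 16 and transmetalated with ZnCl2, with retention, to chloro{(1R)‑1‑[(diisopropylcarbamoyl)oxy]‑4‑methylpent‑3‑en‑1‑yl}zinc F4. Negishi coupling of F4 with F3 (Pd(OAc)2, [HP(t‑Bu)3]BF4, THF, rt to 40 °C) gives, again with retention, (3S)‑2‑[3‑methoxy‑2‑(methoxymethoxy)‑4‑methyl‑5‑(triisopropylsilyloxy)phenyl]‑6‑methylhepta‑1,5‑dien‑3‑yl N,N‑di(propan‑2‑yl)carbamate F5. LiAlH4 in refluxing THF cleaves the carbamate to alcohol 19; MOM, TIPS and the alkenes tolerate this.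

Risk 2, step 5. Addition of the hindered lithiated epoxysilane 10 to the ortho‑substituted boronate 8 may be poor, or boron rather than silicon may be eliminated, giving a vinylsilane. The fallback builds the vinyl boronate from a ketone; it sets out from 6 and returns at 13. Lithiation of 6 (n‑BuLi, THF, 0 °C, giving 7) and quenching with N‑methoxy‑N‑methylacetamide gives 1‑[3‑methoxy‑2‑(methoxymethoxy)‑4‑methyl‑5‑(triisopropylsilyloxy)phenyl]ethan‑1‑one F1. KN(SiMe3)2 and PhNTf2 in THF at −78 °C convert it into 1‑[3‑methoxy‑2‑(methoxymethoxy)‑4‑methyl‑5‑(triisopropylsilyloxy)phenyl]ethenyl trifluoromethanesulfonate F2. Miyaura borylation of F2 (B2pin2, PdCl2(PPh3)2, PPh3, KOPh, toluene, 50 °C) gives 13.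

Risk 3, step 8. Acylation of the hindered secondary allylic alcohol may be slow, and forcing it risks angelate‑to‑tiglate isomerisation. The fallback builds the Z‑alkene after the ester bond is made; it sets out from 19 and returns at 22. Alcohol 19 is esterified with 2‑[bis(2,2,2‑trifluoroethoxy)phosphoryl]propanoic acid (EDC·HCl, DMAP, CH2Cl2, rt) to give (3S)‑2‑[3‑methoxy‑2‑(methoxymethoxy)‑4‑methyl‑5‑(triisopropylsilyloxy)phenyl]‑6‑methylhepta‑1,5‑dien‑3‑yl 2‑[bis(2,2,2‑trifluoroethoxy)phosphoryl]propanoate F6 (mixture at the phosphonate carbon). Still–Gennari olefination of F6 with acetaldehyde (KN(SiMe3)2, 18‑crown‑6, THF, −78 °C) gives the Z‑enoate 22.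

**Further compounds**
F1 | step 5 | 1‑[3‑methoxy‑2‑(methoxymethoxy)‑4‑methyl‑5‑(triisopropylsilyloxy)phenyl]ethan‑1‑one | CC(=O)c1cc(O[Si](C(C)C)(C(C)C)C(C)C)c(C)c(OC)c1OCOC
F2 | step 5 | 1‑[3‑methoxy‑2‑(methoxymethoxy)‑4‑methyl‑5‑(triisopropylsilyloxy)phenyl]ethenyl trifluoromethanesulfonate | C=C(OS(=O)(=O)C(F)(F)F)c1cc(O[Si](C(C)C)(C(C)C)C(C)C)c(C)c(OC)c1OCOC
F3 | step 7 | [5‑(1‑iodoethenyl)‑3‑methoxy‑4‑(methoxymethoxy)‑2‑methylphenoxy]tri(propan‑2‑yl)silane | C=C(I)c1cc(O[Si](C(C)C)(C(C)C)C(C)C)c(C)c(OC)c1OCOC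
F4 | step 7 | chloro{(1R)‑1‑[(diisopropylcarbamoyl)oxy]‑4‑methylpent‑3‑en‑1‑yl}zinc | Cl[Zn][C@H](CC=C(C)C)OC(=O)N(C(C)C)C(C)C
F5 | step 7 | (3S)‑2‑[3‑methoxy‑2‑(methoxymethoxy)‑4‑methyl‑5‑(triisopropylsilyloxy)phenyl]‑6‑methylhepta‑1,5‑dien‑3‑yl N,N‑di(propan‑2‑yl)carbamate | C=C(c1cc(O[Si](C(C)C)(C(C)C)C(C)C)c(C)c(OC)c1OCOC)[C@H](CC=C(C)C)OC(=O)N(C(C)C)C(C)C
F6 | step 8 | (3S)‑2‑[3‑methoxy‑2‑(methoxymethoxy)‑4‑methyl‑5‑(triisopropylsilyloxy)phenyl]‑6‑methylhepta‑1,5‑dien‑3‑yl 2‑[bis(2,2,2‑trifluoroethoxy)phosphoryl]propanoate | C=C(c1cc(O[Si](C(C)C)(C(C)C)C(C)C)c(C)c(OC)c1OCOC)[C@H](CC=C(C)C)OC(=O)C(C)P(=O)(OCC(F)(F)F)OCC(F)(F)F
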